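**Plan**

1. Atom labels are drimane labels: ring A = C1–C5 and C10 (C3 carbinol, C4 gem-dimethyl); ring B = C5–C10 (C6=C7, exocyclic C8=C12, C9 bearing C11H2–O–aryl, C10 bearing methyl C15).
2. Retrosynthesis: cut the C11–O aryl ether (umbelliferone), return C11 to an N-acyl oxazolidinone and C3 to a ketone, then cut C5–C10 and C8–C9 together; the open chain is then cut at C6–C7, C5–C6, C3–C4 and C1–C10.
3. The double cut is possible because ring B is a cyclohexene (C6=C7) carrying the exocyclic C8=C12 methylene and both ring-fusion carbons: this is the adduct of a C5–C8 vinylallene (C12 as allene terminus) and a C9=C10 enoyl alkene tethered through C1–C4.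
4. Forward: the chain is joined from C11 towards C12 (carbocupration fixes the (E)-C9=C10 alkene, an enamine acylation adds C4/C5, then C6 and C7–C8–C12 follow); rings A and B arise together in one intramolecular Diels–Alder step; the coumarin is attached last.
5. Stereochemistry: C9 and C10 from the (S)-4-benzyloxazolidinone (face of the chelated enoyl unit) and the (E)-alkene; C5 from the endo mode (trans fusion); C3 from equatorial hydride delivery by KBH(s-Bu)3.

Key step: step 10

**Route**

Step 1
Reactants: 1 2-(2-bromoethyl)-1,3-dioxane; 2 ethyl but-2-ynoate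
Product: 6 ethyl (2E)-5-(1,3-dioxan-2-yl)-3-methylpent-2-enoate, via Grignard reagent 3 (not isolated), via alkylcopper reagent 4 (not isolated), via alkenylcopper adduct 5 (not isolated)
Conditions: Mg, THF, 25 °C; CuBr·SMe2 (1 equiv), THF, −40 °C; 2, −78 °C; aq NH4Cl, −78 °C
Reagents that add atoms: none
Why: Conjugate addition of an organocopper reagent to an alkynoate (syn-carbocupration) places the new chain cis to copper and hence trans to the ester, so protonation of the alkenylcopper at −78 °C should give the (E)-trisubstituted enoate with the methyl group cis to the ester.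

Step 2
Reactants: 6 ethyl (2E)-5-(1,3-dioxan-2-yl)-3-methylpent-2-enoate
Product: 7 ethyl (2E)-3-methyl-6-oxohex-2-enoate
Conditions: 2 M aq HCl, THF, 50 °C
Reagents that add atoms: water, O
Why: Acid-catalysed acetal hydrolysis should release the C3 aldehyde, the β,β-disubstituted enoate being inert to dilute aqueous acid.

Step 3
Reactants: 7 ethyl (2E)-3-methyl-6-oxohex-2-enoate
Product: 8 (4E)-6-ethoxy-4-methyl-6-oxohex-4-enoic acid
Conditions: NaClO2, NaH2PO4, 2-methylbut-2-ene, t-BuOH/H2O, 0 → 25 °C
Reagents that add atoms: sodium chlorite, [Na+].[O-]Cl=O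
Why: Pinnick oxidation should convert the aldehyde into the acid under buffered conditions that leave the electron-poor alkene untouched, the added alkene scavenging hypochlorous acid.

Step 4
Reactants: 8 (4E)-6-ethoxy-4-methyl-6-oxohex-4-enoic acid; 9 4-(2-methylprop-1-en-1-yl)morpholine
Product: 12 ethyl (2E)-3,7,7-trimethyl-6,8-dioxooct-2-enoate, via acid chloride 10 (not isolated), via iminium chloride 11 (not isolated)
Conditions: (COCl)2, DMF (cat.), CH2Cl2, 0 → 25 °C, evaporate; 9, Et2O, 0 → 25 °C; H2O, 25 °C
Reagents that add atoms: water, O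
Why: Stork-type C-acylation of the β,β-disubstituted aldehyde enamine by the acid chloride gives an acyl iminium salt that cannot enolise, and its hydrolysis should deliver the non-enolisable 2,2-dimethyl-3-oxo aldehyde, installing C4, both methyl groups and C5 at the required oxidation levels in one operation.

Step 5
Reactants: 12 ethyl (2E)-3,7,7-trimethyl-6,8-dioxooct-2-enoate
Product: 13 ethyl (2E,8E)-9-iodo-3,7,7-trimethyl-6-oxonona-2,8-dienoate
Conditions: CrCl2 (6 equiv), CHI3 (2 equiv), THF, 0 → 25 °C
Reagents that add atoms: iodoform, IC(I)I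
Why: Takai olefination is selective for the aldehyde over the hindered ketone and the ester, and should give the (E)-iodoalkene, the quaternary neighbour reinforcing the usual E preference.

Step 6
Reactants: 13 ethyl (2E,8E)-9-iodo-3,7,7-trimethyl-6-oxonona-2,8-dienoate; 14 prop-2-yn-1-ol
Product: 15 ethyl (2E,8E)-12-hydroxy-3,7,7-trimethyl-6-oxododeca-2,8-dien-10-ynoate
Conditions: PdCl2(PPh3)2 (cat.), CuI (cat.), Et3N, THF, 25 °C
Reagents that add atoms: none
Why: Sonogashira coupling of the iodoalkene with the terminal alkyne should proceed with retention of the (E)-geometry under mild amine conditions that ketone and ester tolerate.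

Step 7
Reactants: 15 ethyl (2E,8E)-12-hydroxy-3,7,7-trimethyl-6-oxododeca-2,8-dien-10-ynoate
Product: 18 ethyl (2E,8E)-3,7,7-trimethyl-6-oxododeca-2,8,10,11-tetraenoate, via sulfonylhydrazine adduct 16 (not isolated), via propargylic diazene 17 (not isolated)
Conditions: PPh3, DEAD, THF, −15 °C; 2-NO2C6H4SO2NHNH2, −15 → 23 °C
Reagents that add atoms: none
Why: Myers allene synthesis, in which Mitsunobu N-alkylation of the sulfonylhydrazide by the primary propargylic alcohol, loss of sulfinic acid on warming and retro-ene loss of N2 from the diazene should transpose the alkyne into the terminal allene; the ketone next to the quaternary carbon is expected to be too hindered to condense with the hydrazide at low temperature.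

Step 8
Reactants: 18 ethyl (2E,8E)-3,7,7-trimethyl-6-oxododeca-2,8,10,11-tetraenoate
Product: 19 (2E,8E)-3,7,7-trimethyl-6-oxododeca-2,8,10,11-tetraenoic acid
Conditions: LiOH·H2O, THF/MeOH/H2O, 25 °C; aq HCl to pH 3, 0 °C
Reagents that add atoms: lithium hydroxide, [Li+].[OH-]
Why: Ester saponification should free the acid without affecting the allene, the (E)-alkenes or the ketone, which has no stereocentre to lose.

Step 9
Reactants: 19 (2E,8E)-3,7,7-trimethyl-6-oxododeca-2,8,10,11-tetraenoic acid; 20 (4S)-4-benzyl-1,3-oxazolidin-2-one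
Product: 22 (4S)-4-benzyl-3-[(2E,8E)-3,7,7-trimethyl-6-oxododeca-2,8,10,11-tetraenoyl]-1,3-oxazolidin-2-one, via mixed pivalic anhydride 21 (not isolated)
Conditions: PivCl, Et3N, THF, −20 °C; LiCl, 20, −20 → 25 °C
Reagents that add atoms: none
Why: N-acylation of the oxazolidinone through the mixed pivalic anhydride with LiCl/Et3N activation is a standard route to N-enoyl imides and avoids the strong bases that could isomerise the enoyl alkene or the allene.

Step 10
Reactants: 22 (4S)-4-benzyl-3-[(2E,8E)-3,7,7-trimethyl-6-oxododeca-2,8,10,11-tetraenoyl]-1,3-oxazolidin-2-one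
Product: 23 (4S)-4-benzyl-3-{[(1S,4aR,8aS)-5,5,8a-trimethyl-2-methylidene-6-oxo-1,2,4a,5,6,7,8,8a-octahydronaphthalen-1-yl]carbonyl}-1,3-oxazolidin-2-one (trans-fused)
Conditions: Me2AlCl (2.5 equiv), CH2Cl2, −30 → 0 °C; aq potassium sodium tartrate
Reagents that add atoms: none
Why: Two-point binding of aluminium to both imide carbonyls should lock the enoyl unit s-cis and lower its LUMO, so that the C9=C10 alkene adds to the diene formed by C5=C6 and the inner allene bond C7=C8 in a concerted, asynchronous intramolecular Diels–Alder reaction (closest precedent: Lewis-acid-promoted cycloadditions of trienyl N-acyl oxazolidinones and cycloadditions of tethered vinylallenes). Ring B is closed by the cycloaddition itself through the new bonds C5–C10 and C8–C9, and ring A is closed by the C5–C10 bond across the four-atom tether C1–C4, which folds into a chair. C9 and C10 are set together by the (E)-geometry of the dienophile and by the benzyl group of the (S)-auxiliary, which shields one face of the chelated enoyl unit so that the diene adds to the other. C5 is set relative to C10 by the endo position of the chelated acyl group, which puts the tether anti and should give the trans ring fusion with the C10 methyl cis to C11. The step needs facial and endo selectivity on a hindered trisubstituted dienophile; the chelate and the (E)-alkene are to secure these, while the sp carbon C8 (no inside substituent) and the gem-dimethyl group at C4, which favours the folded conformer, are counted on for reactivity. The allene leaves the C8=C12 methylene and the C6=C7 alkene in place, so ring B needs no later adjustment.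

Step 11
Reactants: 23 (4S)-4-benzyl-3-{[(1S,4aR,8aS)-5,5,8a-trimethyl-2-methylidene-6-oxo-1,2,4a,5,6,7,8,8a-octahydronaphthalen-1-yl]carbonyl}-1,3-oxazolidin-2-one
Product: 24 (4S)-4-benzyl-3-{[(1S,4aR,6R,8aS)-6-hydroxy-5,5,8a-trimethyl-2-methylidene-1,2,4a,5,6,7,8,8a-octahydronaphthalen-1-yl]carbonyl}-1,3-oxazolidin-2-one
Conditions: KBH(s-Bu)3 (1.2 equiv), THF, −78 °C; aq NH4Cl
Reagents that add atoms: none
Why: In this diastereoselective ketone reduction the bulky trialkylborohydride should attack C3 from the equatorial direction and give the axial (3R) alcohol, as is usual for 4,4-dimethyl-3-oxo trans-decalins, while the hindered imide is expected to survive at −78 °C.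

Step 12
Reactants: 24 (4S)-4-benzyl-3-{[(1S,4aR,6R,8aS)-6-hydroxy-5,5,8a-trimethyl-2-methylidene-1,2,4a,5,6,7,8,8a-octahydronaphthalen-1-yl]carbonyl}-1,3-oxazolidin-2-one
Product: 25 (2R,4aS,5S,8aR)-5-(hydroxymethyl)-1,1,4a-trimethyl-6-methylidene-1,2,3,4,4a,5,6,8a-octahydronaphthalen-2-ol
Conditions: LiBH4, H2O (1 equiv), Et2O, 0 → 25 °C
Reagents that add atoms: none
Why: Reductive cleavage of the N-acyl oxazolidinone by LiBH4 in wet ether should reduce the exocyclic carbonyl to the C11 primary alcohol and release the auxiliary without touching the diene or any stereocentre.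

Step 13
Reactants: 25 (2R,4aS,5S,8aR)-5-(hydroxymethyl)-1,1,4a-trimethyl-6-methylidene-1,2,3,4,4a,5,6,8a-octahydronaphthalen-2-ol; 26 umbelliferone (7-hydroxy-2H-chromen-2-one)
Product: 27 7-{[(1S,4aR,6R,8aS)-6-hydroxy-5,5,8a-trimethyl-2-methylidene-1,2,4a,5,6,7,8,8a-octahydronaphthalen-1-yl]methoxy}-2H-chromen-2-one (CNP0259618.3)
Conditions: PPh3, DIAD, THF, 0 → 25 °C
Reagents that add atoms: none
Why: In the Mitsunobu etherification the acidic coumarin phenol should be alkylated by the activated primary C11 alcohol, while the axial C3 alcohol beside the gem-dimethyl carbon is too hindered to react, so no protecting group is needed.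

**Compound list**

1 | 2-(2-bromoethyl)-1,3-dioxane | BrCCC1OCCCO1 | starting material
2 | ethyl but-2-ynoate | CCOC(=O)C#CC | starting material
3 | [2-(1,3-dioxan-2-yl)ethyl]magnesium bromide | Br[Mg]CCC1OCCCO1 | intermediate (not isolated)
4 | [2-(1,3-dioxan-2-yl)ethyl]copper, as its MgBr2 complex | [Cu]CCC1OCCCO1 | intermediate (not isolated)
5 | ethyl (2Z)-2-cuprio-5-(1,3-dioxan-2-yl)-3-methylpent-2-enoate (copper cis to the new chain) | CCOC(=O)/C([Cu])=C(\C)CCC1OCCCO1 | intermediate (not isolated)
6 | ethyl (2E)-5-(1,3-dioxan-2-yl)-3-methylpent-2-enoate | CCOC(=O)/C=C(\C)CCC1OCCCO1 | intermediate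
7 | ethyl (2E)-3-methyl-6-oxohex-2-enoate | CCOC(=O)/C=C(\C)CCC=O | intermediate
8 | (4E)-6-ethoxy-4-methyl-6-oxohex-4-enoic acid | CCOC(=O)/C=C(\C)CCC(=O)O | intermediate
9 | 4-(2-methylprop-1-en-1-yl)morpholine | CC(C)=CN1CCOCC1 | starting material
10 | ethyl (2E)-6-chloro-3-methyl-6-oxohex-2-enoate | CCOC(=O)/C=C(\C)CCC(Cl)=O | intermediate (not isolated)
11 | 4-[(6E)-8-ethoxy-2,2,6-trimethyl-3,8-dioxooct-6-en-1-ylidene]morpholin-4-ium chloride | CCOC(=O)/C=C(\C)CCC(=O)C(C)(C)C=[N+]1CCOCC1.[Cl-] | intermediate (not isolated)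
12 | ethyl (2E)-3,7,7-trimethyl-6,8-dioxooct-2-enoate | CCOC(=O)/C=C(\C)CCC(=O)C(C)(C)C=O | intermediate
13 | ethyl (2E,8E)-9-iodo-3,7,7-trimethyl-6-oxonona-2,8-dienoate | CCOC(=O)/C=C(\C)CCC(=O)C(C)(C)/C=C/I | intermediate
14 | prop-2-yn-1-ol | OCC#C | starting material
15 | ethyl (2E,8E)-12-hydroxy-3,7,7-trimethyl-6-oxododeca-2,8-dien-10-ynoate | CCOC(=O)/C=C(\C)CCC(=O)C(C)(C)/C=C/C#CCO | intermediate
16 | ethyl (2E,8E)-3,7,7-trimethyl-12-[1-(2-nitrobenzenesulfonyl)hydrazin-1-yl]-6-oxododeca-2,8-dien-10-ynoate | CCOC(=O)/C=C(\C)CCC(=O)C(C)(C)/C=C/C#CCN(N)S(=O)(=O)c1ccccc1[N+](=O)[O-] | intermediate (not isolated)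
17 | ethyl (2E,8E)-12-diazenyl-3,7,7-trimethyl-6-oxododeca-2,8-dien-10-ynoate | CCOC(=O)/C=C(\C)CCC(=O)C(C)(C)/C=C/C#CCN=N | intermediate (not isolated)
18 | ethyl (2E,8E)-3,7,7-trimethyl-6-oxododeca-2,8,10,11-tetraenoate | CCOC(=O)/C=C(\C)CCC(=O)C(C)(C)/C=C/C=C=C | intermediate
19 | (2E,8E)-3,7,7-trimethyl-6-oxododeca-2,8,10,11-tetraenoic acid | C=C=C/C=C/C(C)(C)C(=O)CC/C(C)=C/C(=O)O | intermediate
20 | (4S)-4-benzyl-1,3-oxazolidin-2-one | O=C1N[C@@H](Cc2ccccc2)CO1 | starting material
21 | 2,2-dimethylpropanoic (2E,8E)-3,7,7-trimethyl-6-oxododeca-2,8,10,11-tetraenoic anhydride | C=C=C/C=C/C(C)(C)C(=O)CC/C(C)=C/C(=O)OC(=O)C(C)(C)C | intermediate (not isolated)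
22 | (4S)-4-benzyl-3-[(2E,8E)-3,7,7-trimethyl-6-oxododeca-2,8,10,11-tetraenoyl]-1,3-oxazolidin-2-one | C=C=C/C=C/C(C)(C)C(=O)CC/C(C)=C/C(=O)N1[C@@H](Cc2ccccc2)COC1=O | intermediate
23 | (4S)-4-benzyl-3-{[(1S,4aR,8aS)-5,5,8a-trimethyl-2-methylidene-6-oxo-1,2,4a,5,6,7,8,8a-octahydronaphthalen-1-yl]carbonyl}-1,3-oxazolidin-2-one | C=C1C=C[C@H]2C(C)(C)C(=O)CC[C@]2(C)[C@H]1C(=O)N1[C@@H](Cc3ccccc3)COC1=O | intermediate
24 | (4S)-4-benzyl-3-{[(1S,4aR,6R,8aS)-6-hydroxy-5,5,8a-trimethyl-2-methylidene-1,2,4a,5,6,7,8,8a-octahydronaphthalen-1-yl]carbonyl}-1,3-oxazolidin-2-one | C=C1C=C[C@H]2C(C)(C)[C@H](O)CC[C@]2(C)[C@H]1C(=O)N1[C@@H](Cc3ccccc3)COC1=O | intermediate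
25 | (2R,4aS,5S,8aR)-5-(hydroxymethyl)-1,1,4a-trimethyl-6-methylidene-1,2,3,4,4a,5,6,8a-octahydronaphthalen-2-ol | C=C1C=C[C@H]2C(C)(C)[C@H](O)CC[C@]2(C)[C@H]1CO | intermediate
26 | umbelliferone (7-hydroxy-2H-chromen-2-one) | O=c1ccc2ccc(O)cc2o1 | starting material
27 | 7-{[(1S,4aR,6R,8aS)-6-hydroxy-5,5,8a-trimethyl-2-methylidene-1,2,4a,5,6,7,8,8a-octahydronaphthalen-1-yl]methoxy}-2H-chromen-2-one | C=C1C=C[C@H]2C(C)(C)[C@H](O)CC[C@]2(C)[C@H]1COc1ccc2ccc(=O)oc2c1 | target

**Step count**

Total: 13 steps. Longest linear sequence: 13 steps (1 and 2 to 27).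

**Steps most likely to fail**

Step 10 (cycloaddition). The chelated β,β-disubstituted enoyl imide may react too slowly, so that Lewis-acid-induced oligomerisation of the vinylallene overtakes ring closure, or the diene may add with poor facial or endo/exo discrimination. The fallback sets out from 18 and returns at 25. It replaces the two-point-bound imide by an aldehyde dienophile and the auxiliary by a chiral Lewis acid as the source of asymmetry. Ester 18 would be reduced with DIBAL (CH2Cl2, −78 °C) at both the ester and the ketone to (2E,8E)-3,7,7-trimethyldodeca-2,8,10,11-tetraene-1,6-diol F1. Dess–Martin periodinane (NaHCO3, CH2Cl2) would oxidise both carbinols to (2E,8E)-3,7,7-trimethyl-6-oxododeca-2,8,10,11-tetraenal F2. The intramolecular Diels–Alder reaction of this enal would be run with a triflimide-activated oxazaborolidine, tetrahydro-1-(2-methylphenyl)-3,3-diphenyl-1H,3H-pyrrolo[1,2-c][1,3,2]oxazaborole with HNTf2, using the one enantiomer that the facial sense requires (CH2Cl2, −40 °C). This catalyst class is established for trienal cycloadditions and should give (1S,4aR,8aS)-5,5,8a-trimethyl-2-methylidene-6-oxo-1,2,4a,5,6,7,8,8a-octahydronaphthalene-1-carbaldehyde F3. This aldehyde would be reduced at once with excess KBH(s-Bu)3 (THF, −78 °C), taking the aldehyde to the primary alcohol and the ketone to the axial alcohol, to rejoin the route at diol 25. Steps 8, 9, 11 and 12 are then not needed.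

Step 13 (etherification). Displacement at the β-branched C11 oxyphosphonium centre may be slow, and elimination towards C9, which would extend the diene, may compete. The fallback sets out from 25 and returns at 27. It reverses the polarity so that the alcohol acts as the nucleophile in a Buchwald–Hartwig-type C–O coupling with commercial 7-bromo-2H-chromen-2-one. Conditions would be Pd2(dba)3, 2-(di-tert-butylphosphino)-3-methoxy-6-methyl-2',4',6'-triisopropylbiphenyl, Cs2CO3, toluene, 90 °C. The primary alcohol should couple in preference to the hindered secondary one, and no new intermediate is formed.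

Step 12 (auxiliary removal). Hydride may attack the ring carbonyl of the oxazolidinone instead of the acyl carbonyl, which is shielded by quaternary C10 and the C8 methylene, leading to ring opening of the auxiliary. The fallback sets out from 24 and returns at 25. Lithium hydroperoxide (LiOH, H2O2, THF/H2O, 0 °C; Na2SO3), which is selective for the exocyclic carbonyl of hindered imides, would give (1S,4aR,6R,8aS)-6-hydroxy-5,5,8a-trimethyl-2-methylidene-1,2,4a,5,6,7,8,8a-octahydronaphthalene-1-carboxylic acid F4. Reduction of this acid with LiAlH4 (THF, 0 °C → reflux) would give diol 25.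

**Further compounds**

F1 | step 10 | (2E,8E)-3,7,7-trimethyldodeca-2,8,10,11-tetraene-1,6-diol (racemic at C6) | C=C=C/C=C/C(C)(C)C(O)CC/C(C)=C/CO
F2 | step 10 | (2E,8E)-3,7,7-trimethyl-6-oxododeca-2,8,10,11-tetraenal | C=C=C/C=C/C(C)(C)C(=O)CC/C(C)=C/C=O
F3 | step 10 | (1S,4aR,8aS)-5,5,8a-trimethyl-2-methylidene-6-oxo-1,2,4a,5,6,7,8,8a-octahydronaphthalene-1-carbaldehyde | C=C1C=C[C@H]2C(C)(C)C(=O)CC[C@]2(C)[C@H]1C=O
F0 | step 13 | none | none
F4 | step 12 | (1S,4aR,6R,8aS)-6-hydroxy-5,5,8a-trimethyl-2-methylidene-1,2,4a,5,6,7,8,8a-octahydronaphthalene-1-carboxylic acid | C=C1C=C[C@H]2C(C)(C)[C@H](O)CC[C@]2(C)[C@H]1C(=O)O
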